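**Retrosynthetic overview**
1. Target 35 ⇐ ten-membered ketone 29 by acetonide removal, C6 angeloylation, C4 acetylation, C1 desilylation and unmasking of the α-methylene lactone (carried as its Me2NH adduct).
2. Ten-membered carbocycle (formed last) ⇐ C2–C3 bond by a proposed intramolecular nickel-catalysed reductive acyl–alkyl coupling of iodo thioester 28; no stereocentre is made in the ring closure.
3. 28 ⇐ C6–C7 bond by indium Barbier allylation of aldehyde 19 with 3-(bromomethyl)butenolide 13 (sets C6 and C7, delivers the α-methylene lactone), then a temporary C4/C6 acetonide.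
4. 13 ⇐ iridium-catalysed 2-(alkoxycarbonyl)allylation/lactonisation of alcohol 6 (γ-lactone formed first, sets C8); 6 ⇐ Brown anti-crotylation of 1 (sets C1, C10); 19 ⇐ copper–bis(oxazoline) Mukaiyama aldol of benzyl pyruvate (sets C4).
5. Ring order: γ-lactone (step 5) → 1,3-dioxane protecting ring (step 11) → ten-membered ring (step 17).

Assumption: names use germacranolide numbering of the target (C1 CHOH, C3 C=O, C4 C(CH3)OAc, C6 CH–OAng, C7/C8 lactone fusion with C8–O, C10 CH(CH3), C11/C12/C13 lactone α-carbon, carbonyl and exocyclic CH2); TBS = tert-butyldimethylsilyl, TBSO = its ether; amine adducts 24–34 are carried as C11 epimer mixtures, a centre erased in step 22.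

**Step 1**
Reactants: 1 2-(TBSO)acetaldehyde
Product: 3 (2R,3R)-1-(TBSO)-3-methylpent-4-en-2-ol, via borinate 2 (not isolated)
Conditions: trans-2-butene, n-BuLi, KOtBu, THF, −78 to −45 °C; (+)-Ipc2BOMe, −78 °C; BF3·OEt2; then 1, −78 °C; NaOH, H2O2
Reagents that add atoms: trans-2-butene (C/C=C/C)
Why: Brown asymmetric crotylboration: the (E)-crotylborane adds through a chair Zimmerman–Traxler transition state (anti C1/C10 relationship) and the isopinocampheyl groups from (−)-α-pinene select the re face of the aldehyde, setting both centres.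

**Step 2**
Reactants: 3 (2R,3R)-1-(TBSO)-3-methylpent-4-en-2-ol
Product: 4 (3R,4R)-4,5-bis(TBSO)-3-methylpent-1-ene
Conditions: TBSOTf, 2,6-lutidine, CH2Cl2, −78 → 0 °C
Reagents that add atoms: tert-butyldimethylsilyl triflate (CC(C)(C)[Si](C)(C)OS(=O)(=O)C(F)(F)F)
Why: Standard silyl ether formation on the secondary alcohol; no stereocentre is touched.

**Step 3**
Reactants: 4 (3R,4R)-4,5-bis(TBSO)-3-methylpent-1-ene
Product: 6 (3R,4R)-4,5-bis(TBSO)-3-methylpentan-1-ol, via alkylborane 5 (not isolated)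
Conditions: 9-BBN, THF, 0 °C → rt; then NaOH, H2O2
Reagents that add atoms: hydrogen peroxide (OO)
Why: Anti-Markovnikov hydroboration–oxidation of the terminal alkene places the hydroxyl on C8 without touching the existing centres.

**Step 4**
Reactants: 7 methyl 2-(hydroxymethyl)acrylate
Product: 8 methyl 2-{[(tert-butoxycarbonyl)oxy]methyl}acrylate
Conditions: Boc2O, DMAP (cat.), CH2Cl2, 0 °C → rt
Reagents that add atoms: di-tert-butyl dicarbonate (CC(C)(C)OC(=O)OC(=O)OC(C)(C)C)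
Why: DMAP-catalysed O-acylation gives the allylic carbonate that serves as the 2-(alkoxycarbonyl)allyl donor.

**Step 5**
Reactants: 6 (3R,4R)-4,5-bis(TBSO)-3-methylpentan-1-ol; 8 methyl 2-{[(tert-butoxycarbonyl)oxy]methyl}acrylate
Product: 11 (5R)-5-[(2R,3R)-3,4-bis(TBSO)-2-methylbutyl]-3-methylideneoxolan-2-one, via aldehyde 9 (not isolated), via hydroxy ester 10 (not isolated)
Conditions: [Ir(cod)Cl]2 (2.5 mol %), (S)-SEGPHOS (5 mol %), 4-chloro-3-nitrobenzoic acid (10 mol %), Cs2CO3 (20 mol %), THF, 60 °C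
Reagents that add atoms: none
Why: Iridium-catalysed transfer-hydrogenative 2-(alkoxycarbonyl)allylation from the alcohol oxidation level (Krische type): the alcohol is dehydrogenated to 9, the chiral π-allyliridium adds under catalyst control to set C8 (R), and hydroxy ester 10 lactonises in situ.

**Step 6**
Reactants: 11 (5R)-5-[(2R,3R)-3,4-bis(TBSO)-2-methylbutyl]-3-methylideneoxolan-2-one
Product: 13 (5R)-3-(bromomethyl)-5-[(2R,3R)-3,4-bis(TBSO)-2-methylbutyl]furan-2(5H)-one, via dibromide 12 (not isolated)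
Conditions: Br2, CH2Cl2, 0 °C (dark); then Et3N, 0 °C → rt
Reagents that add atoms: bromine (BrBr)
Why: Bromine addition to the exocyclic alkene followed by amine-induced E2 loss of HBr (ring C7–H with the tertiary C11–Br) gives the conjugated endocyclic butenolide bearing the allylic bromide; C8 is not involved.

**Step 7**
Reactants: 14 S-ethyl ethanethioate
Product: 16 1-(ethylsulfanyl)-1-(trimethylsilyloxy)ethene, via lithium enolate 15 (not isolated)
Conditions: LiN(iPr)2, THF, −78 °C; Me3SiCl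
Reagents that add atoms: chlorotrimethylsilane (C[Si](C)(C)Cl)
Why: Kinetic enolisation of the thioester and O-silylation give the silyl ketene acetal.

**Step 8**
Reactants: 16 1-(ethylsulfanyl)-1-(trimethylsilyloxy)ethene; 17 benzyl 2-oxopropanoate
Product: 18 benzyl (2R)-4-(ethylsulfanyl)-2-methyl-4-oxo-2-(trimethylsilyloxy)butanoate
Conditions: Cu(OTf)2 (10 mol %), (R,R)-tBu-box (11 mol %), THF, −78 °C; neutral work-up
Reagents that add atoms: none
Why: Evans copper–bis(oxazoline)-catalysed enantioselective Mukaiyama aldol addition to a pyruvate: the keto ester chelates the square-planar divalent copper centre, the tert-butyl groups shield one face and set the C4 tertiary centre (R), and silyl transfer gives the TMS ether directly.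

**Step 9**
Reactants: 18 benzyl (2R)-4-(ethylsulfanyl)-2-methyl-4-oxo-2-(trimethylsilyloxy)butanoate
Product: 19 benzyl (2R)-2-methyl-4-oxo-2-(trimethylsilyloxy)butanoate
Conditions: Et3SiH, 10% Pd/C, acetone, rt
Reagents that add atoms: none
Why: Fukuyama reduction: palladium inserts into the C(acyl)–S bond and the silane delivers hydride, giving the aldehyde without touching the benzyl ester or the quaternary centre.

**Step 10**
Reactants: 13 (5R)-3-(bromomethyl)-5-[(2R,3R)-3,4-bis(TBSO)-2-methylbutyl]furan-2(5H)-one; 19 benzyl (2R)-2-methyl-4-oxo-2-(trimethylsilyloxy)butanoate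
Product: 21 benzyl (2R,4S)-4-{(2R,3R)-2-[(2R,3R)-3,4-bis(TBSO)-2-methylbutyl]-4-methylidene-5-oxooxolan-3-yl}-4-hydroxy-2-methyl-2-(trimethylsilyloxy)butanoate, via allylindium dibromide 20 (not isolated)
Conditions: In powder, THF/H2O (3:1), rt; used crude in step 11
Reagents that add atoms: none
Why: Indium-mediated Barbier allylation with a 2-(bromomethyl)enoate-type donor: the allylindium reacts at its γ-carbon (C7) on the butenolide face anti to the C8 side chain through a chair transition state with the aldehyde chain equatorial, which sets C7 (trans to C8) and C6 and releases the α-methylene lactone.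

**Step 11**
Reactants: 21 Barbier adduct (TMS ether)
Product: 23 benzyl (4R,6S)-6-{(2R,3R)-2-[(2R,3R)-3,4-bis(TBSO)-2-methylbutyl]-4-methylidene-5-oxooxolan-3-yl}-2,2,4-trimethyl-1,3-dioxane-4-carboxylate, via diol 22 (not isolated)
Conditions: PPTS, MeOH, 0 °C; then 2,2-dimethoxypropane, PPTS, acetone, rt
Reagents that add atoms: 2,2-dimethoxypropane (COC(C)(C)OC)
Why: Acid-catalysed methanolysis of the tertiary TMS ether and transketalisation give the acetonide of the syn-1,3-diol, which blocks γ-lactonisation onto the ester and preorganises the chain (both chain ends equatorial).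

**Step 12**
Reactants: 23 acetonide benzyl ester
Product: 24 benzyl (4R,6S)-6-{(2R,3R)-2-[(2R,3R)-3,4-bis(TBSO)-2-methylbutyl]-4-[(dimethylamino)methyl]-5-oxooxolan-3-yl}-2,2,4-trimethyl-1,3-dioxane-4-carboxylate
Conditions: Me2NH (2 M in THF), 0 °C → rt
Reagents that add atoms: dimethylamine (CNC)
Why: Aza-Michael addition masks the α-methylene lactone as a Mannich base (safe towards hydrogenation, radicals and nucleophiles); the new C11 centre is erased in step 22.

**Step 13**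
Reactants: 24 amine-masked benzyl ester
Product: 25 (4R,6S)-6-{(2R,3R)-2-[(2R,3R)-3,4-bis(TBSO)-2-methylbutyl]-4-[(dimethylamino)methyl]-5-oxooxolan-3-yl}-2,2,4-trimethyl-1,3-dioxane-4-carboxylic acid
Conditions: H2 (1 atm), 10% Pd/C, EtOAc, rt
Reagents that add atoms: none
Why: Hydrogenolysis of the benzyl ester frees the hindered acid; silyl ethers, acetonide and the saturated lactone are inert.

**Step 14**
Reactants: 25 carboxylic acid
Product: 26 S-(pyridin-2-yl) (4R,6S)-6-{(2R,3R)-2-[(2R,3R)-3,4-bis(TBSO)-2-methylbutyl]-4-[(dimethylamino)methyl]-5-oxooxolan-3-yl}-2,2,4-trimethyl-1,3-dioxane-4-carbothioate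
Conditions: 2,2'-dipyridyl disulfide, PPh3, CH2Cl2, rt
Reagents that add atoms: 2,2'-dipyridyl disulfide (c1ccc(SSc2ccccn2)nc1)
Why: Mukaiyama redox condensation converts the acid into the S-2-pyridyl thioester, the acyl donor for step 17.

**Step 15**
Reactants: 26 pyridyl thioester (bis-TBS)
Product: 27 S-(pyridin-2-yl) (4R,6S)-6-{(2R,3R)-4-[(dimethylamino)methyl]-2-[(2R,3R)-4-hydroxy-2-methyl-3-(TBSO)butyl]-5-oxooxolan-3-yl}-2,2,4-trimethyl-1,3-dioxane-4-carbothioate
Conditions: HF·pyridine, pyridine, THF, 0 °C; used at once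
Reagents that add atoms: none
Why: Buffered fluoride cleaves the primary silyl ether chemoselectively in the presence of the hindered secondary one.

**Step 16**
Reactants: 27 primary alcohol
Product: 28 S-(pyridin-2-yl) (4R,6S)-6-{(2R,3R)-4-[(dimethylamino)methyl]-2-[(2R,3R)-4-iodo-2-methyl-3-(TBSO)butyl]-5-oxooxolan-3-yl}-2,2,4-trimethyl-1,3-dioxane-4-carbothioate
Conditions: I2, PPh3, imidazole, CH2Cl2, 0 °C
Reagents that add atoms: iodine (II)
Why: Appel-type iodination of the primary alcohol by SN2 at C2; C1 is untouched.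

**Step 17**
Reactants: 28 iodo thioester
Product: 29 (1S,4R,6S,7R,8R,10R)-13-(dimethylamino)-4,6-(isopropylidenedioxy)-3-oxo-1-(TBSO)germacran-12,8-olide
Conditions: NiBr2·diglyme (30 mol %), 4,4'-di-tert-butyl-2,2'-bipyridine (33 mol %), Mn powder, DMA/THF, 25 °C, syringe-pump addition of 28 (final 2 mM)
Reagents that add atoms: none
Why: Proposed new method: an intramolecular nickel-catalysed reductive acyl–alkyl cross-electrophile coupling (macroketonisation) in which zerovalent nickel (bipyridine-ligated) inserts, helped by pyridine-N chelation, into the C(acyl)–S bond to give a divalent acyl–nickel species, the tethered primary iodide is turned by halogen-atom abstraction at monovalent nickel into the C2 radical, this radical is captured at the acyl–nickel centre, and reductive elimination from trivalent nickel forms the C2–C3 bond and the ten-membered ring while Mn returns nickel to the low-valent state; radical capture avoids the β-silyloxy elimination of a discrete organometallic, no stereocentre is formed, and the trans-lactone and the syn-acetonide hold C2 and C3 close; the closest known reaction type is the intermolecular nickel-catalysed reductive coupling of S-2-pyridyl thioesters or acid chlorides with alkyl iodides to give ketones, used here as a medium-ring closure with an α-quaternary α-alkoxy acyl donor.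

**Step 18**
Reactants: 29 macrocyclic ketone acetonide
Product: 30 (1S,4R,6S,7R,8R,10R)-13-(dimethylamino)-4,6-dihydroxy-3-oxo-1-(TBSO)germacran-12,8-olide
Conditions: AcOH/THF/H2O (3:1:1), 40 °C
Reagents that add atoms: none
Why: Mild aqueous acid hydrolysis of the acetonide; the secondary TBS ether and the lactone survive, and the aqueous medium keeps any C6-OH/C3 hemiketal reversible.

**Step 19**
Reactants: 30 diol
Product: 31 (1S,4R,6S,7S,8R,10R)-6-(angeloyloxy)-13-(dimethylamino)-4-hydroxy-3-oxo-1-(TBSO)germacran-12,8-olide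
Conditions: angelic acid, 2,4,6-trichlorobenzoyl chloride, Et3N, toluene, rt; then 30, 75 °C (no DMAP)
Reagents that add atoms: angelic acid (C/C=C(/C)C(=O)O)
Why: Yamaguchi esterification with the preformed mixed anhydride acylates the secondary C6 hydroxyl selectively over the tertiary C4 hydroxyl, and the DMAP-free protocol keeps the (Z)-geometry of the angelate.

**Step 20**
Reactants: 31 6-angelate
Product: 32 (1S,4R,6S,7S,8R,10R)-4-acetoxy-6-(angeloyloxy)-13-(dimethylamino)-3-oxo-1-(TBSO)germacran-12,8-olide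
Conditions: Ac2O, DMAP, Et3N, CH2Cl2, 40 °C
Reagents that add atoms: acetic anhydride (CC(=O)OC(C)=O)
Why: DMAP-catalysed acetylation (N-acetylpyridinium) of the tertiary α-ketol hydroxyl, with C1 still protected.

**Step 21**
Reactants: 32 diester silyl ether
Product: 33 (1S,4R,6S,7S,8R,10R)-4-acetoxy-6-(angeloyloxy)-13-(dimethylamino)-1-hydroxy-3-oxogermacran-12,8-olide
Conditions: HF·pyridine, THF, 0 °C → rt
Reagents that add atoms: none
Why: Mildly acidic fluoride desilylation of the secondary TBS ether avoids retro-aldol or β-elimination of the β-hydroxy ketone.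

**Step 22**
Reactants: 33 amine-masked target
Product: 35 (1S,4R,6S,7S,8R,10R)-4-acetoxy-6-(angeloyloxy)-1-hydroxy-3-oxogermacr-11(13)-en-12,8-olide, via ammonium iodide 34 (not isolated)
Conditions: MeI, THF, rt; then sat. aq. NaHCO3, rt
Reagents that add atoms: none
Why: N-Methylation and E1cB (Hofmann-type retro-Michael) loss of trimethylamine under bicarbonate regenerate the exocyclic α-methylene lactone, giving the target.

**Compound list**
1 | 2-(TBSO)acetaldehyde | O=CCO[Si](C)(C)C(C)(C)C | starting material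
2 | (2R,3R)-1-(TBSO)-3-methylpent-4-en-2-yl diisopinocampheylborinate (Ipc from (−)-α-pinene) | C=C[C@@H](C)[C@@H](OB([C@H]1C[C@H]2C[C@@H]([C@@H]1C)C2(C)C)[C@H]1C[C@H]2C[C@@H]([C@@H]1C)C2(C)C)CO[Si](C)(C)C(C)(C)C | intermediate
3 | (2R,3R)-1-(TBSO)-3-methylpent-4-en-2-ol | C=C[C@@H](C)[C@@H](O)CO[Si](C)(C)C(C)(C)C | intermediate
4 | (3R,4R)-4,5-bis(TBSO)-3-methylpent-1-ene | C=C[C@@H](C)[C@@H](O[Si](C)(C)C(C)(C)C)CO[Si](C)(C)C(C)(C)C | intermediate
5 | 9-[(3R,4R)-4,5-bis(TBSO)-3-methylpentyl]-9-borabicyclo[3.3.1]nonane | B1(CC[C@@H](C)[C@@H](O[Si](C)(C)C(C)(C)C)CO[Si](C)(C)C(C)(C)C)C2CCCC1CCC2 | intermediate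
6 | (3R,4R)-4,5-bis(TBSO)-3-methylpentan-1-ol | OCC[C@@H](C)[C@@H](O[Si](C)(C)C(C)(C)C)CO[Si](C)(C)C(C)(C)C | intermediate
7 | methyl 2-(hydroxymethyl)acrylate | C=C(CO)C(=O)OC | starting material
8 | methyl 2-{[(tert-butoxycarbonyl)oxy]methyl}acrylate | C=C(COC(=O)OC(C)(C)C)C(=O)OC | intermediate
9 | (3R,4R)-4,5-bis(TBSO)-3-methylpentanal | O=CC[C@@H](C)[C@@H](O[Si](C)(C)C(C)(C)C)CO[Si](C)(C)C(C)(C)C | intermediate
10 | methyl (4R,6R,7R)-7,8-bis(TBSO)-4-hydroxy-6-methyl-2-methylideneoctanoate | C=C(C[C@H](O)C[C@@H](C)[C@@H](O[Si](C)(C)C(C)(C)C)CO[Si](C)(C)C(C)(C)C)C(=O)OC | intermediate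
11 | (5R)-5-[(2R,3R)-3,4-bis(TBSO)-2-methylbutyl]-3-methylideneoxolan-2-one | C=C1C(=O)O[C@H](C[C@@H](C)[C@@H](O[Si](C)(C)C(C)(C)C)CO[Si](C)(C)C(C)(C)C)C1 | intermediate
12 | (5R)-3-bromo-3-(bromomethyl)-5-[(2R,3R)-3,4-bis(TBSO)-2-methylbutyl]oxolan-2-one (C3 epimers) | BrCC1(Br)C(=O)O[C@H](C[C@@H](C)[C@@H](O[Si](C)(C)C(C)(C)C)CO[Si](C)(C)C(C)(C)C)C1 | intermediate
13 | (5R)-3-(bromomethyl)-5-[(2R,3R)-3,4-bis(TBSO)-2-methylbutyl]furan-2(5H)-one | BrCC1=C[C@@H](C[C@@H](C)[C@@H](O[Si](C)(C)C(C)(C)C)CO[Si](C)(C)C(C)(C)C)OC1=O | intermediate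
14 | S-ethyl ethanethioate | CC(=O)SCC | starting material
15 | lithium 1-(ethylsulfanyl)ethenolate | [Li+].C=C([O-])SCC | intermediate
16 | 1-(ethylsulfanyl)-1-(trimethylsilyloxy)ethene | C=C(O[Si](C)(C)C)SCC | intermediate
17 | benzyl 2-oxopropanoate (benzyl pyruvate) | CC(=O)C(=O)OCc1ccccc1 | starting material
18 | benzyl (2R)-4-(ethylsulfanyl)-2-methyl-4-oxo-2-(trimethylsilyloxy)butanoate | O=C(OCc1ccccc1)[C@](C)(O[Si](C)(C)C)CC(=O)SCC | intermediate
19 | benzyl (2R)-2-methyl-4-oxo-2-(trimethylsilyloxy)butanoate | O=CC[C@@](C)(O[Si](C)(C)C)C(=O)OCc1ccccc1 | intermediate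
20 | {[(5R)-5-[(2R,3R)-3,4-bis(TBSO)-2-methylbutyl]-2-oxo-2,5-dihydrofuran-3-yl]methyl}indium dibromide | Br[In](Br)CC1=C[C@@H](C[C@@H](C)[C@@H](O[Si](C)(C)C(C)(C)C)CO[Si](C)(C)C(C)(C)C)OC1=O | intermediate
21 | benzyl (2R,4S)-4-{(2R,3R)-2-[(2R,3R)-3,4-bis(TBSO)-2-methylbutyl]-4-methylidene-5-oxooxolan-3-yl}-4-hydroxy-2-methyl-2-(trimethylsilyloxy)butanoate | C=C1C(=O)O[C@H](C[C@@H](C)[C@@H](O[Si](C)(C)C(C)(C)C)CO[Si](C)(C)C(C)(C)C)[C@H]1[C@@H](O)C[C@@](C)(O[Si](C)(C)C)C(=O)OCc1ccccc1 | intermediate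
22 | benzyl (2R,4S)-4-{(2R,3R)-2-[(2R,3R)-3,4-bis(TBSO)-2-methylbutyl]-4-methylidene-5-oxooxolan-3-yl}-2,4-dihydroxy-2-methylbutanoate | C=C1C(=O)O[C@H](C[C@@H](C)[C@@H](O[Si](C)(C)C(C)(C)C)CO[Si](C)(C)C(C)(C)C)[C@H]1[C@@H](O)C[C@@](C)(O)C(=O)OCc1ccccc1 | intermediate
23 | benzyl (4R,6S)-6-{(2R,3R)-2-[(2R,3R)-3,4-bis(TBSO)-2-methylbutyl]-4-methylidene-5-oxooxolan-3-yl}-2,2,4-trimethyl-1,3-dioxane-4-carboxylate | C=C1C(=O)O[C@H](C[C@@H](C)[C@@H](O[Si](C)(C)C(C)(C)C)CO[Si](C)(C)C(C)(C)C)[C@H]1[C@@H]2C[C@](C)(C(=O)OCc3ccccc3)OC(C)(C)O2 | intermediate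
24 | benzyl (4R,6S)-6-{(2R,3R)-2-[(2R,3R)-3,4-bis(TBSO)-2-methylbutyl]-4-[(dimethylamino)methyl]-5-oxooxolan-3-yl}-2,2,4-trimethyl-1,3-dioxane-4-carboxylate (oxolane C4 epimers) | CN(C)CC1C(=O)O[C@H](C[C@@H](C)[C@@H](O[Si](C)(C)C(C)(C)C)CO[Si](C)(C)C(C)(C)C)[C@H]1[C@@H]2C[C@](C)(C(=O)OCc3ccccc3)OC(C)(C)O2 | intermediate
25 | (4R,6S)-6-{(2R,3R)-2-[(2R,3R)-3,4-bis(TBSO)-2-methylbutyl]-4-[(dimethylamino)methyl]-5-oxooxolan-3-yl}-2,2,4-trimethyl-1,3-dioxane-4-carboxylic acid | CN(C)CC1C(=O)O[C@H](C[C@@H](C)[C@@H](O[Si](C)(C)C(C)(C)C)CO[Si](C)(C)C(C)(C)C)[C@H]1[C@@H]2C[C@](C)(C(=O)O)OC(C)(C)O2 | intermediate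
26 | S-(pyridin-2-yl) (4R,6S)-6-{(2R,3R)-2-[(2R,3R)-3,4-bis(TBSO)-2-methylbutyl]-4-[(dimethylamino)methyl]-5-oxooxolan-3-yl}-2,2,4-trimethyl-1,3-dioxane-4-carbothioate | CN(C)CC1C(=O)O[C@H](C[C@@H](C)[C@@H](O[Si](C)(C)C(C)(C)C)CO[Si](C)(C)C(C)(C)C)[C@H]1[C@@H]2C[C@](C)(C(=O)Sc3ccccn3)OC(C)(C)O2 | intermediate
27 | S-(pyridin-2-yl) (4R,6S)-6-{(2R,3R)-4-[(dimethylamino)methyl]-2-[(2R,3R)-4-hydroxy-2-methyl-3-(TBSO)butyl]-5-oxooxolan-3-yl}-2,2,4-trimethyl-1,3-dioxane-4-carbothioate | CN(C)CC1C(=O)O[C@H](C[C@@H](C)[C@@H](O[Si](C)(C)C(C)(C)C)CO)[C@H]1[C@@H]2C[C@](C)(C(=O)Sc3ccccn3)OC(C)(C)O2 | intermediate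
28 | S-(pyridin-2-yl) (4R,6S)-6-{(2R,3R)-4-[(dimethylamino)methyl]-2-[(2R,3R)-4-iodo-2-methyl-3-(TBSO)butyl]-5-oxooxolan-3-yl}-2,2,4-trimethyl-1,3-dioxane-4-carbothioate | CN(C)CC1C(=O)O[C@H](C[C@@H](C)[C@@H](O[Si](C)(C)C(C)(C)C)CI)[C@H]1[C@@H]2C[C@](C)(C(=O)Sc3ccccn3)OC(C)(C)O2 | intermediate
29 | (1S,4R,6S,7R,8R,10R)-13-(dimethylamino)-4,6-(isopropylidenedioxy)-3-oxo-1-(TBSO)germacran-12,8-olide (C11 epimers) | CN(C)CC1C(=O)O[C@@H]2C[C@@H](C)[C@@H](O[Si](C)(C)C(C)(C)C)CC(=O)[C@](C)(OC(C)(C)O3)C[C@H]3[C@@H]12 | intermediate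
30 | (1S,4R,6S,7R,8R,10R)-13-(dimethylamino)-4,6-dihydroxy-3-oxo-1-(TBSO)germacran-12,8-olide (C11 epimers) | CN(C)CC1C(=O)O[C@@H]2C[C@@H](C)[C@@H](O[Si](C)(C)C(C)(C)C)CC(=O)[C@](C)(O)C[C@H](O)[C@@H]12 | intermediate
31 | (1S,4R,6S,7S,8R,10R)-6-(angeloyloxy)-13-(dimethylamino)-4-hydroxy-3-oxo-1-(TBSO)germacran-12,8-olide (C11 epimers) | CN(C)CC1C(=O)O[C@@H]2C[C@@H](C)[C@@H](O[Si](C)(C)C(C)(C)C)CC(=O)[C@](C)(O)C[C@H](OC(=O)/C(C)=C\C)[C@@H]12 | intermediate
32 | (1S,4R,6S,7S,8R,10R)-4-acetoxy-6-(angeloyloxy)-13-(dimethylamino)-3-oxo-1-(TBSO)germacran-12,8-olide (C11 epimers) | CN(C)CC1C(=O)O[C@@H]2C[C@@H](C)[C@@H](O[Si](C)(C)C(C)(C)C)CC(=O)[C@](C)(OC(C)=O)C[C@H](OC(=O)/C(C)=C\C)[C@@H]12 | intermediate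
33 | (1S,4R,6S,7S,8R,10R)-4-acetoxy-6-(angeloyloxy)-13-(dimethylamino)-1-hydroxy-3-oxogermacran-12,8-olide (C11 epimers) | CN(C)CC1C(=O)O[C@@H]2C[C@@H](C)[C@@H](O)CC(=O)[C@](C)(OC(C)=O)C[C@H](OC(=O)/C(C)=C\C)[C@@H]12 | intermediate
34 | (1S,4R,6S,7S,8R,10R)-4-acetoxy-6-(angeloyloxy)-1-hydroxy-3-oxo-13-(trimethylammonio)germacran-12,8-olide iodide (C11 epimers) | C[N+](C)(C)CC1C(=O)O[C@@H]2C[C@@H](C)[C@@H](O)CC(=O)[C@](C)(OC(C)=O)C[C@H](OC(=O)/C(C)=C\C)[C@@H]12.[I-] | intermediate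
35 | (1S,4R,6S,7S,8R,10R)-4-acetoxy-6-(angeloyloxy)-1-hydroxy-3-oxogermacr-11(13)-en-12,8-olide (CNP0141210.6) | C=C1C(=O)O[C@@H]2C[C@@H](C)[C@@H](O)CC(=O)[C@](C)(OC(C)=O)C[C@H](OC(=O)/C(C)=C\C)[C@@H]12 | target

**Totals**
Total step count: 22. Longest linear sequence: 18 steps (1, 2, 3, 5, 6, then 10–22).

**Steps most likely to fail**

Step 17 (proposed new ring closure). Risks are medium-ring strain, the hindered α-quaternary acyl donor, decarbonylation of the acyl–nickel species, and reduction or dimerisation of the iodide. The fallback uses known chemistry and moves the ring closure to C1=C2; it sets out from acid 25 and returns at 29. The acid is activated with carbonyldiimidazole and C-acylated with the magnesium enolate of (dimethoxyphosphoryl)acetic acid (MgCl2, Et3N, decarboxylation) to give the β-ketophosphonate F1. HF·pyridine removes both silyl groups to give the diol F2, and NaIO4 cleaves the C1–C2 glycol to the C1 aldehyde F3. A Horner–Wadsworth–Emmons macrocyclisation under Masamune–Roush conditions (LiCl, iPr2NEt, MeCN, high dilution) closes the ring to the (E)-enone F4. Copper-catalysed asymmetric conjugate borylation (CuCl, NaOtBu, Josiphos-type ligand chosen for the 1S product, B2pin2, MeOH) gives the pinacol boronate F5. Oxidation with NaBO3·4H2O proceeds with retention to the β-hydroxy ketone F6, and TBSOTf/2,6-lutidine then gives 29. C1 is re-set under catalyst control in this fallback, which may be mismatched with the macrocycle's own facial bias.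

Step 10 (Barbier union). The risk is incomplete control at C6 (chair versus open transition state) or γ-lactonisation of the free C6 hydroxyl. The fallback sets C6 by hydroxyl-directed reduction instead of by the allylation; it sets out from 21 (as a C6-epimer mixture) and returns at 22. Dess–Martin periodinane oxidises both epimers to the C6 ketone F7. Citric acid in MeOH removes the TMS group to give the β-hydroxy ketone F8. Narasaka–Prasad reduction (Et2BOMe, NaBH4, THF/MeOH, −78 °C) delivers hydride through the boron chelate and gives diol 22, which enters the second stage of step 11 to give 23. This does not correct C7, which relies on attack anti to the C8 side chain.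

Step 20 (acetylation of the hindered tertiary α-ketol hydroxyl). The risk is sluggish acylation with competing elimination at C1 or angelate isomerisation under forcing conditions. The fallback delivers the acetyl group intramolecularly; it sets out from diol 30 and returns at 32. Trimethyl orthoacetate with PPTS gives the six-membered cyclic orthoacetate F9. Brief treatment with aqueous acetic acid opens it under kinetic control to the ester on the more hindered tertiary oxygen, by analogy with the classical corticosteroid 17-monoester synthesis, giving the 4-acetate 6-alcohol F10. Yamaguchi angeloylation of F10 under the conditions of step 19 gives 32. The regiochemistry of the orthoester opening rests on that analogy.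

**Further compounds**
F1 | step 17 | dimethyl {2-[(4R,6S)-6-{(2R,3R)-2-[(2R,3R)-3,4-bis(TBSO)-2-methylbutyl]-4-[(dimethylamino)methyl]-5-oxooxolan-3-yl}-2,2,4-trimethyl-1,3-dioxan-4-yl]-2-oxoethyl}phosphonate | CN(C)CC1C(=O)O[C@H](C[C@@H](C)[C@@H](O[Si](C)(C)C(C)(C)C)CO[Si](C)(C)C(C)(C)C)[C@H]1[C@@H]2C[C@](C)(C(=O)CP(=O)(OC)OC)OC(C)(C)O2
F2 | step 17 | dimethyl {2-[(4R,6S)-6-{(2R,3R)-2-[(2R,3R)-3,4-dihydroxy-2-methylbutyl]-4-[(dimethylamino)methyl]-5-oxooxolan-3-yl}-2,2,4-trimethyl-1,3-dioxan-4-yl]-2-oxoethyl}phosphonate | CN(C)CC1C(=O)O[C@H](C[C@@H](C)[C@@H](O)CO)[C@H]1[C@@H]2C[C@](C)(C(=O)CP(=O)(OC)OC)OC(C)(C)O2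
F3 | step 17 | dimethyl {2-[(4R,6S)-6-{(2R,3R)-4-[(dimethylamino)methyl]-2-[(2R)-2-methyl-3-oxopropyl]-5-oxooxolan-3-yl}-2,2,4-trimethyl-1,3-dioxan-4-yl]-2-oxoethyl}phosphonate | CN(C)CC1C(=O)O[C@H](C[C@@H](C)C=O)[C@H]1[C@@H]2C[C@](C)(C(=O)CP(=O)(OC)OC)OC(C)(C)O2
F4 | step 17 | (1E,4R,6S,7R,8R,10R)-13-(dimethylamino)-4,6-(isopropylidenedioxy)-3-oxogermacr-1-en-12,8-olide (C11 epimers) | CN(C)CC1C(=O)O[C@@H]2C[C@@H](C)/C=C/C(=O)[C@](C)(OC(C)(C)O3)C[C@H]3[C@@H]12
F5 | step 17 | 13-(dimethylamino)-4,6-(isopropylidenedioxy)-3-oxo-1-(4,4,5,5-tetramethyl-1,3,2-dioxaborolan-2-yl)germacran-12,8-olide (C1 configured as in 29) | CN(C)CC1C(=O)O[C@@H]2C[C@@H](C)[C@@H](B4OC(C)(C)C(C)(C)O4)CC(=O)[C@](C)(OC(C)(C)O3)C[C@H]3[C@@H]12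
F6 | step 17 | (1S,4R,6S,7R,8R,10R)-13-(dimethylamino)-1-hydroxy-4,6-(isopropylidenedioxy)-3-oxogermacran-12,8-olide (C11 epimers) | CN(C)CC1C(=O)O[C@@H]2C[C@@H](C)[C@@H](O)CC(=O)[C@](C)(OC(C)(C)O3)C[C@H]3[C@@H]12
F7 | step 10 | benzyl (2R)-4-{(2R,3S)-2-[(2R,3R)-3,4-bis(TBSO)-2-methylbutyl]-4-methylidene-5-oxooxolan-3-yl}-2-methyl-4-oxo-2-(trimethylsilyloxy)butanoate | C=C1C(=O)O[C@H](C[C@@H](C)[C@@H](O[Si](C)(C)C(C)(C)C)CO[Si](C)(C)C(C)(C)C)[C@H]1C(=O)C[C@@](C)(O[Si](C)(C)C)C(=O)OCc1ccccc1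
F8 | step 10 | benzyl (2R)-4-{(2R,3S)-2-[(2R,3R)-3,4-bis(TBSO)-2-methylbutyl]-4-methylidene-5-oxooxolan-3-yl}-2-hydroxy-2-methyl-4-oxobutanoate | C=C1C(=O)O[C@H](C[C@@H](C)[C@@H](O[Si](C)(C)C(C)(C)C)CO[Si](C)(C)C(C)(C)C)[C@H]1C(=O)C[C@@](C)(O)C(=O)OCc1ccccc1
F9 | step 20 | 13-(dimethylamino)-4,6-[(1-methoxyethylidene)dioxy]-3-oxo-1-(TBSO)germacran-12,8-olide (cyclic orthoacetate of 30) | CN(C)CC1C(=O)O[C@@H]2C[C@@H](C)[C@@H](O[Si](C)(C)C(C)(C)C)CC(=O)[C@](C)(OC(C)(OC)O3)C[C@H]3[C@@H]12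
F10 | step 20 | (1S,4R,6S,7R,8R,10R)-4-acetoxy-13-(dimethylamino)-6-hydroxy-3-oxo-1-(TBSO)germacran-12,8-olide (C11 epimers) | CN(C)CC1C(=O)O[C@@H]2C[C@@H](C)[C@@H](O[Si](C)(C)C(C)(C)C)CC(=O)[C@](C)(OC(C)=O)C[C@H](O)[C@@H]12
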